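Each flavone half is cut at O1–C2 and then at C4a–C8a. This unfolds each ring A (C4a, C5, C6, C7, C8, C8a), a phloroglucinol acylated at C4a, into a linear chain from C2 to C8a that is oxygenated at alternate carbons. The precursor is a diaryl ether with two ArC(=O)CH2C(=O)CH2 arms, each ending in a 6-substituted 4-hydroxy-2-pyranone that stores C5 to C8a as a lactone. In one operation Mg(OMe)2 opens both lactones and each C4a carbanion closes onto its C8a ester carbonyl, so both carbocyclic rings A form without protecting groups; acid then closes both rings C.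

Key step: step 4

Remark: locants C2 to C8a are flavone locants and apply to both halves (unit 1 sits on the methoxy-bearing ring B, unit 2 on the other ring B). Polyketo compounds are drawn as keto tautomers and polyanions as lithium salts with localised charges.

Step 1
Reactants: 1 methyl 3-hydroxy-4-methoxybenzoate; 2 methyl 4-fluorobenzoate
Product: 3 methyl 4-methoxy-3-[4-(methoxycarbonyl)phenoxy]benzoate
Conditions: Cs2CO3 (1.5 equiv), dry DMSO, 110 °C
Reagents that add atoms: none
Why: Nucleophilic aromatic substitution (SNAr): the phenoxide of 1 adds para to the ester of 2, the anionic σ-adduct is stabilised by that ester and fluoride leaves, while any ester exchange is degenerate because both esters are methyl.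

Step 2
Reactants: 4 4-hydroxy-6-methyl-2H-pyran-2-one (triacetic acid lactone)
Product: 7 4-hydroxy-6-(2-oxopropyl)-2H-pyran-2-one, via dilithium lactone dianion 5 (not isolated), via dilithium tetrahedral adduct 6 (not isolated)
Conditions: LiN(iPr)2 (2.1 equiv), THF, −78 to −20 °C; N-methoxy-N-methylacetamide (1.2 equiv), −78 to 0 °C; 1 M HCl
Reagents that add atoms: N-methoxy-N-methylacetamide, CC(=O)N(C)OC
Why: C-acylation of a dicarbonyl-type dianion: the second deprotonation of 4 gives the vinylogous carbanion at the 6-methyl group, the most nucleophilic site of 5, and the N-methoxy-N-methyl amide stops at the Li-chelated adduct 6, so the acidic ketone 7 appears only on the acid quench and can neither drain unreacted dianion nor be acylated again.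

Step 3
Reactants: 7 4-hydroxy-6-(2-oxopropyl)-2H-pyran-2-one; 3 methyl 4-methoxy-3-[4-(methoxycarbonyl)phenoxy]benzoate
Product: 9 4-hydroxy-6-[4-(3-{4-[4-(4-hydroxy-2-oxo-2H-pyran-6-yl)-3-oxobutanoyl]phenoxy}-4-methoxyphenyl)-2,4-dioxobutyl]-2H-pyran-2-one, via trilithium trianion 8 (not isolated)
Conditions: 7 (4.4 equiv), LiN(iPr)2 (14 equiv), THF, −78 to 0 °C; 3 (1 equiv), 0 °C to rt; cold 2 M HCl
Reagents that add atoms: none
Why: Twofold Claisen condensation of a multiple anion with a non-enolisable aromatic ester: the last-formed terminal methylene carbanion of 8 is its least stabilised and most nucleophilic carbon, so each ester of 3 is attacked there, and the second equivalent of 8 per ester takes up the proton of the new 1,3-diketone, which shields it from retro-Claisen cleavage and leaves the surplus 7 recoverable.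

Step 4
Reactants: 9 4-hydroxy-6-[4-(3-{4-[4-(4-hydroxy-2-oxo-2H-pyran-6-yl)-3-oxobutanoyl]phenoxy}-4-methoxyphenyl)-2,4-dioxobutyl]-2H-pyran-2-one
Product: 11 1-(2,4,6-trihydroxyphenyl)-3-[4-methoxy-3-(4-{3-oxo-3-(2,4,6-trihydroxyphenyl)propanoyl}phenoxy)phenyl]propane-1,3-dione, via ring-opened bis(methyl tetraoxononanoate) 10 (not isolated)
Conditions: Mg(OMe)2 (12 equiv), dry MeOH, Ar, rt to 60 °C; cold 1 M HCl
Reagents that add atoms: none
Why: Because C4a cannot reach C8a while the pyranone is intact, methoxide first adds to each lactone carbonyl C8a and opens it to the methyl polyketo ester 10, whose 1,3-dicarbonyl units sit on magnesium as chelated enolates. The C4a carbanion, flanked by the C4 and C5 carbonyls, then attacks the C8a ester carbonyl, methoxide leaves and the cyclohexane-1,3,5-trione tautomerises to the phloroglucinol, so 9 and 11 are isomers and nothing has to be oxidised, reduced or deprotected. The closest known reaction type is the Mg(OMe)2-induced ring opening and Claisen recyclisation of 6-(2-oxoalkyl)-4-hydroxy-2-pyranones to acylphloroglucinols, applied here twice in one molecule to arms that the diaryl ether keeps apart. Ring A of unit 1 and ring A of unit 2 each close in a 6-exo-trig mode at the ester carbonyl (6-(enolendo)-exo-trig for the C4a=C5 enolate), and no stereocentre is created. The selectivity needed is Claisen closure (C4a to C8a) over the aldol closures C8 to C4, C3 to C7 and C6 to C2 that would give resorcinol-type rings; it is secured by the non-hydrolytic, fully deprotonating medium, in which all four ketones of each chain are masked as Mg-bound enolates and the methyl ester is the only neutral carbonyl left, and by the lactone mask, which keeps C5 to C8a out of any aldol until that ester is unveiled. Since the hydroxyls on C5 and C8a of each new ring are equivalent by symmetry, the later closure of ring C has only one outcome.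

Step 5
Reactants: 11 1-(2,4,6-trihydroxyphenyl)-3-[4-methoxy-3-(4-{3-oxo-3-(2,4,6-trihydroxyphenyl)propanoyl}phenoxy)phenyl]propane-1,3-dione
Product: 12 4'-O-methylochnaflavone, 2-{3-[4-(5,7-dihydroxy-4-oxo-4H-chromen-2-yl)phenoxy]-4-methoxyphenyl}-5,7-dihydroxy-4H-chromen-4-one
Conditions: crude 11, AcOH, H2SO4 (0.5% v/v), 95 °C
Reagents that add atoms: none
Why: Acid-catalysed cyclodehydration of a 1-(2-hydroxyaryl)-3-arylpropane-1,3-dione, the ring-closing stage of a Baker–Venkataraman flavone synthesis: an ortho hydroxyl of each phloroglucinol ring adds to the protonated aroyl carbonyl C2 and water is lost to form the 4-pyranone ring C, the two ortho hydroxyls being equivalent so that only the 5,7-dihydroxy pattern can arise, while the aryl methyl ether and the diaryl ether are inert to this acid.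

Compound list
1 | methyl 3-hydroxy-4-methoxybenzoate (methyl isovanillate) | COC(=O)c1ccc(OC)c(O)c1 | starting material
2 | methyl 4-fluorobenzoate | COC(=O)c1ccc(F)cc1 | starting material
3 | methyl 4-methoxy-3-[4-(methoxycarbonyl)phenoxy]benzoate | COC(=O)c1ccc(Oc2cc(C(=O)OC)ccc2OC)cc1 | intermediate
4 | 4-hydroxy-6-methyl-2H-pyran-2-one (triacetic acid lactone) | Cc1cc(O)cc(=O)o1 | starting material
5 | dilithium salt of the dianion of 4 (4-oxide, carbanion at the 6-methylene), not isolated | [Li+].[Li+].[CH2-]c1cc([O-])cc(=O)o1 | intermediate
6 | dilithium 6-{2-[methoxy(methyl)amino]-2-oxidopropyl}-2-oxo-2H-pyran-4-olate (racemic tetrahedral adduct, centre lost on work-up), not isolated | [Li+].[Li+].CC([O-])(Cc1cc([O-])cc(=O)o1)N(C)OC | intermediate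
7 | 4-hydroxy-6-(2-oxopropyl)-2H-pyran-2-one | CC(=O)Cc1cc(O)cc(=O)o1 | intermediate
8 | trilithium salt of the trianion of 7 (4-oxide, carbanions at the ring-bound methylene and at the terminal methyl), not isolated | [Li+].[Li+].[Li+].[CH2-]C(=O)[CH-]c1cc([O-])cc(=O)o1 | intermediate
9 | 4-hydroxy-6-[4-(3-{4-[4-(4-hydroxy-2-oxo-2H-pyran-6-yl)-3-oxobutanoyl]phenoxy}-4-methoxyphenyl)-2,4-dioxobutyl]-2H-pyran-2-one (3 with each CO2Me replaced by C(=O)CH2C(=O)CH2 bonded to position 6 of a 4-hydroxy-2-pyranone) | COc1ccc(C(=O)CC(=O)Cc2cc(O)cc(=O)o2)cc1Oc1ccc(C(=O)CC(=O)Cc2cc(O)cc(=O)o2)cc1 | intermediate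
10 | methyl 9-{4-methoxy-3-[4-(9-methoxy-3,5,7,9-tetraoxononanoyl)phenoxy]phenyl}-3,5,7,9-tetraoxononanoate (formed as its Mg-bound enolate, not isolated) | COc1ccc(C(=O)CC(=O)CC(=O)CC(=O)CC(=O)OC)cc1Oc1ccc(C(=O)CC(=O)CC(=O)CC(=O)CC(=O)OC)cc1 | intermediate
11 | 1-(2,4,6-trihydroxyphenyl)-3-[4-methoxy-3-(4-{3-oxo-3-(2,4,6-trihydroxyphenyl)propanoyl}phenoxy)phenyl]propane-1,3-dione | COc1ccc(C(=O)CC(=O)c2c(O)cc(O)cc2O)cc1Oc1ccc(C(=O)CC(=O)c2c(O)cc(O)cc2O)cc1 | intermediate
12 | 4'-O-methylochnaflavone (achiral) | COc1ccc(-c2cc(=O)c3c(O)cc(O)cc3o2)cc1Oc1ccc(-c2cc(=O)c3c(O)cc(O)cc3o2)cc1 | target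

Total step count: 5. Longest linear sequence: 4 steps (4 to 7 to 9 to 11 to 12, or 1 to 3 to 9 to 11 to 12).

Steps most likely to fail

Step 4 (key step). The opened chains may fold by aldol instead of Claisen closure in one or both arms, the pyranonate rings may resist opening, or methoxide may cleave the aroylacetyl unit by retro-Claisen reaction. The fallback sets out from 3 and comes back at 11, building ring A from a preformed phloroglucinol instead of folding it. Saponification of 3 (LiOH, THF–water, then HCl) should give 3-(4-carboxyphenoxy)-4-methoxybenzoic acid F1. Oxalyl chloride with catalytic DMF in CH2Cl2 should convert it into 3-[4-(chlorocarbonyl)phenoxy]-4-methoxybenzoyl chloride F2. Commercial 2',4',6'-trihydroxyacetophenone is deprotonated with LiN(SiMe3)2 (about 4.5 equiv) in THF at −78 °C to its tetralithium salt F3, and F2 is added to 2.4 equiv of it. C-aroylation at the enolate carbon, a Baker–Venkataraman-type acyl transfer done directly on the polyanion, should give 11 after acidic work-up. Any O-aroylated material should rearrange to the same diketone under the excess base. Compound 11 then enters step 5 unchanged.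

Step 3. The second aroylation may stall at the mono-acylated ester, proton exchange with the enolised product may drain the trianion, or the trianion may be poorly soluble. The fallback sets out from 3 and comes back at 9. Direct aminolysis of both esters of 3 with MeNH(OMe)·HCl and iPrMgCl (THF, −20 °C) should give 4-methoxy-N-methoxy-N-methyl-3-{4-[methoxy(methyl)carbamoyl]phenoxy}benzamide F4. Trianion 8 (2.5 equiv, made as in step 3) should add once to each amide carbonyl to give the chelated hexalithium bis-adduct F5, which can neither enolise nor collapse in the flask. The acid quench then releases 9, so product acidity no longer competes with the acylation.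

Step 2. The acetyl donor may transfer a proton to the dianion, or acyl transfer may go to the pyranone oxygen, so that 4 is returned. The fallback sets out from 4 and comes back at 7. Dianion 5 is trapped with acetaldehyde at −78 °C in an aldol addition at the 6-methylene carbon to give racemic 4-hydroxy-6-(2-hydroxypropyl)-2H-pyran-2-one F6. Oxidation of the secondary alcohol with IBX in DMSO at rt should then give 7.

Further compounds
F1 | step 4 | 3-(4-carboxyphenoxy)-4-methoxybenzoic acid | COc1ccc(C(=O)O)cc1Oc1ccc(C(=O)O)cc1
F2 | step 4 | 3-[4-(chlorocarbonyl)phenoxy]-4-methoxybenzoyl chloride | COc1ccc(C(=O)Cl)cc1Oc1ccc(C(=O)Cl)cc1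
F3 | step 4 | tetralithium salt of the tetraanion of 2',4',6'-trihydroxyacetophenone | [Li+].[Li+].[Li+].[Li+].[CH2-]C(=O)c1c([O-])cc([O-])cc1[O-]
F4 | step 3 | 4-methoxy-N-methoxy-N-methyl-3-{4-[methoxy(methyl)carbamoyl]phenoxy}benzamide | COc1ccc(C(=O)N(C)OC)cc1Oc1ccc(C(=O)N(C)OC)cc1
F5 | step 3 | hexalithium salt of the bis(tetrahedral adduct) of F4 with two trianions 8 (mixture of stereoisomers at the two aminal carbons, centres lost on work-up) | [Li+].[Li+].[Li+].[Li+].[Li+].[Li+].COc1ccc(C([O-])(CC(=O)[CH-]c2cc([O-])cc(=O)o2)N(C)OC)cc1Oc1ccc(C([O-])(CC(=O)[CH-]c2cc([O-])cc(=O)o2)N(C)OC)cc1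
F6 | step 2 | racemic 4-hydroxy-6-(2-hydroxypropyl)-2H-pyran-2-one | CC(O)Cc1cc(O)cc(=O)o1
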